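**Retrosynthetic overview**
1. Target: 4-methoxybenzoic acid with an (E)-4-hydroxy-3-methylbut-2-enyl chain at C3 and a (2E,4R)-4-hydroxy-3,7-dimethylocta-2,6-dienyl chain at C5. The last operations are desilylation and ester hydrolysis.
2. The C6'=C7' isopropylidene end comes from cross-metathesis of a terminal alkene with 2-methyl-2-butene.
3. Key bond C4'–C5': Brown asymmetric allylboration of an aryl-substituted (E)-2-methylenal, which sets the only stereocentre (4R).
4. Both (E)-2-methylenal units come from cross-metathesis of aryl allyl groups with methacrolein. The first allyl is installed by O-allylation and Claisen rearrangement, the second by Stille coupling at a bromide kept as a handle, so the two chains are built one after the other.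
5. No ring is formed; the benzene ring is bought as methyl 3-bromo-4-hydroxybenzoate.

Assumption: all numbered starting materials are bought, and reagents that donate atoms are numbered as compounds.

**Route**

Step 1
Reactants: 1 methyl 3-bromo-4-hydroxybenzoate; 2 allyl bromide
Product: 3 methyl 4-(allyloxy)-3-bromobenzoate
Conditions: K2CO3, acetone, reflux
Reagents that add atoms: allyl bromide (2), C=CCBr
Why: Williamson ether synthesis; the acidic phenol (ortho-Br, para-ester) is O-alkylated cleanly by the allylic bromide.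

Step 2
Reactants: 3 methyl 4-(allyloxy)-3-bromobenzoate
Product: 5 methyl 3-allyl-5-bromo-4-hydroxybenzoate, via ortho-dienone 4 (not isolated)
Conditions: N,N-diethylaniline, 200 °C, sealed tube
Reagents that add atoms: none
Why: Aromatic Claisen rearrangement; the [3,3] shift goes to the only free ortho position and the dienone tautomerises back to the phenol.

Step 3
Reactants: 5 methyl 3-allyl-5-bromo-4-hydroxybenzoate; 6 iodomethane
Product: 7 methyl 3-allyl-5-bromo-4-methoxybenzoate
Conditions: MeI, K2CO3, DMF, rt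
Reagents that add atoms: iodomethane (6), CI
Why: SN2 O-methylation of the phenoxide fixes the methyl ether of the target.

Step 4
Reactants: 7 methyl 3-allyl-5-bromo-4-methoxybenzoate; 8 methacrolein
Product: 9 methyl 3-bromo-4-methoxy-5-[(2E)-3-methyl-4-oxobut-2-en-1-yl]benzoate
Conditions: methacrolein (8 equiv), second-generation Grubbs catalyst RuCl2(=CHPh)(H2IMes)(PCy3) (5 mol%), 1,4-benzoquinone (10 mol%), CH2Cl2, 40 °C
Reagents that add atoms: methacrolein (8), CC(=C)C=O
Why: Olefin cross-metathesis of a terminal alkene with excess methacrolein gives the trisubstituted enal as the E isomer (formyl trans to the benzylic CH2) under thermodynamic control, and benzoquinone suppresses allyl-to-propenyl migration.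

Step 5
Reactants: 9 methyl 3-bromo-4-methoxy-5-[(2E)-3-methyl-4-oxobut-2-en-1-yl]benzoate
Product: 10 methyl 3-bromo-5-[(2E)-4-hydroxy-3-methylbut-2-en-1-yl]-4-methoxybenzoate
Conditions: NaBH4, CeCl3·7H2O, MeOH, 0 °C
Reagents that add atoms: none
Why: Luche 1,2-reduction of the enal leaves the ester, the aryl bromide and the E alkene untouched.

Step 6
Reactants: 10 methyl 3-bromo-5-[(2E)-4-hydroxy-3-methylbut-2-en-1-yl]-4-methoxybenzoate; 11 tert-butyldimethylsilyl chloride
Product: 12 methyl 3-bromo-5-[(2E)-4-(tert-butyldimethylsilyloxy)-3-methylbut-2-en-1-yl]-4-methoxybenzoate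
Conditions: TBSCl, imidazole, DMF, rt
Reagents that add atoms: tert-butyldimethylsilyl chloride (11), CC(C)(C)[Si](C)(C)Cl
Why: Silylation of the primary allylic alcohol masks it against the cross-coupling, the allylborane and the later metathesis steps.

Step 7
Reactants: 12 methyl 3-bromo-5-[(2E)-4-(tert-butyldimethylsilyloxy)-3-methylbut-2-en-1-yl]-4-methoxybenzoate; 13 allyltributylstannane
Product: 14 methyl 3-allyl-5-[(2E)-4-(tert-butyldimethylsilyloxy)-3-methylbut-2-en-1-yl]-4-methoxybenzoate
Conditions: allylSnBu3, Pd(PPh3)4 (5 mol%), toluene, 110 °C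
Reagents that add atoms: allyltributylstannane (13), C=CC[Sn](CCCC)(CCCC)CCCC
Why: Stille coupling (oxidative addition of zerovalent palladium into the aryl bromide, allyl transfer from tin, reductive elimination) tolerates the ester, the silyl ether and the trisubstituted alkene.

Step 8
Reactants: 14 methyl 3-allyl-5-[(2E)-4-(tert-butyldimethylsilyloxy)-3-methylbut-2-en-1-yl]-4-methoxybenzoate; 8 methacrolein
Product: 15 methyl 3-[(2E)-4-(tert-butyldimethylsilyloxy)-3-methylbut-2-en-1-yl]-4-methoxy-5-[(2E)-3-methyl-4-oxobut-2-en-1-yl]benzoate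
Conditions: methacrolein (8 equiv), second-generation Grubbs catalyst RuCl2(=CHPh)(H2IMes)(PCy3) (5 mol%), 1,4-benzoquinone (10 mol%), CH2Cl2, 40 °C
Reagents that add atoms: methacrolein (8), CC(=C)C=O
Why: Cross-metathesis engages only the monosubstituted alkene (the trisubstituted silyloxymethyl alkene is a spectator) and gives the E enal as in step 4.

Step 9
Reactants: 15 methyl 3-[(2E)-4-(tert-butyldimethylsilyloxy)-3-methylbut-2-en-1-yl]-4-methoxy-5-[(2E)-3-methyl-4-oxobut-2-en-1-yl]benzoate; 16 allylmagnesium bromide; 17 (+)-B-methoxydiisopinocampheylborane (the antipode made from (−)-α-pinene)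
Product: 19 methyl 3-[(2E)-4-(tert-butyldimethylsilyloxy)-3-methylbut-2-en-1-yl]-5-[(2E,4R)-4-hydroxy-3-methylhepta-2,6-dien-1-yl]-4-methoxybenzoate, via diisopinocampheylborinate 18 (not isolated)
Conditions: 17 (1.5 equiv), allylMgBr (1.4 equiv), Et2O, 0 °C → rt, 1 h; then 15, Et2O, −78 °C, 3 h; then NaBO3·4H2O, THF/H2O, rt
Reagents that add atoms: allylmagnesium bromide (16), C=CC[Mg]Br
Why: Brown asymmetric allylboration through a closed chair six-membered transition state, in which the isopinocampheyl groups from (−)-α-pinene direct the allyl group to the Re face of the enal carbonyl and so set 4R (this reagent class gives very high ee with (E)-2-methylenals); the ester is inert at −78 °C and the buffered perborate work-up frees the alcohol without hydrolysing it.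

Step 10
Reactants: 19 methyl 3-[(2E)-4-(tert-butyldimethylsilyloxy)-3-methylbut-2-en-1-yl]-5-[(2E,4R)-4-hydroxy-3-methylhepta-2,6-dien-1-yl]-4-methoxybenzoate; 20 2-methyl-2-butene
Product: 21 methyl 3-[(2E)-4-(tert-butyldimethylsilyloxy)-3-methylbut-2-en-1-yl]-5-[(2E,4R)-4-hydroxy-3,7-dimethylocta-2,6-dien-1-yl]-4-methoxybenzoate
Conditions: 2-methyl-2-butene (large excess, co-solvent), second-generation Grubbs catalyst RuCl2(=CHPh)(H2IMes)(PCy3) (5 mol%), CH2Cl2, 35 °C, sealed
Reagents that add atoms: 2-methyl-2-butene (20), CC=C(C)C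
Why: Cross-metathesis with 2-methyl-2-butene converts only the terminal vinyl group into the isopropylidene (prenyl) end, while the two trisubstituted alkenes and the carbinol stereocentre are untouched.

Step 11
Reactants: 21 methyl 3-[(2E)-4-(tert-butyldimethylsilyloxy)-3-methylbut-2-en-1-yl]-5-[(2E,4R)-4-hydroxy-3,7-dimethylocta-2,6-dien-1-yl]-4-methoxybenzoate
Product: 22 methyl 3-[(2E)-4-hydroxy-3-methylbut-2-en-1-yl]-5-[(2E,4R)-4-hydroxy-3,7-dimethylocta-2,6-dien-1-yl]-4-methoxybenzoate
Conditions: Bu4NF, THF, 0 °C → rt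
Reagents that add atoms: none
Why: Fluoride-driven desilylation (strong Si–F bond) frees the primary allylic alcohol under non-acidic conditions, so the secondary allylic alcohol cannot ionise.

Step 12
Reactants: 22 methyl 3-[(2E)-4-hydroxy-3-methylbut-2-en-1-yl]-5-[(2E,4R)-4-hydroxy-3,7-dimethylocta-2,6-dien-1-yl]-4-methoxybenzoate; 23 lithium hydroxide
Product: 25 3-[(2E)-4-hydroxy-3-methylbut-2-en-1-yl]-5-[(2E,4R)-4-hydroxy-3,7-dimethylocta-2,6-dien-1-yl]-4-methoxybenzoic acid (CNP0122795.1), via lithium carboxylate 24 (not isolated)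
Conditions: LiOH·H2O, THF/MeOH/H2O (3:1:1), rt; then 1 M HCl to pH 4, 0 °C
Reagents that add atoms: lithium hydroxide (23), [Li+].[OH-]
Why: Saponification of the unhindered methyl benzoate by acyl substitution, followed by cold, mild acidification that does not disturb the allylic alcohols or the stereocentre.

**Compound list**
1 | methyl 3-bromo-4-hydroxybenzoate | COC(=O)c1ccc(O)c(Br)c1 | starting material
2 | allyl bromide | C=CCBr | starting material
3 | methyl 4-(allyloxy)-3-bromobenzoate | COC(=O)c1ccc(OCC=C)c(Br)c1 | intermediate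
4 | methyl 3-allyl-5-bromo-4-oxocyclohexa-1,5-diene-1-carboxylate (ortho-dienone, racemic, not isolated) | COC(=O)C1=CC(CC=C)C(=O)C(Br)=C1 | intermediate
5 | methyl 3-allyl-5-bromo-4-hydroxybenzoate | COC(=O)c1cc(Br)c(O)c(CC=C)c1 | intermediate
6 | iodomethane | CI | starting material
7 | methyl 3-allyl-5-bromo-4-methoxybenzoate | COC(=O)c1cc(Br)c(OC)c(CC=C)c1 | intermediate
8 | methacrolein | CC(=C)C=O | starting material
9 | methyl 3-bromo-4-methoxy-5-[(2E)-3-methyl-4-oxobut-2-en-1-yl]benzoate | COC(=O)c1cc(Br)c(OC)c(C/C=C(\C)C=O)c1 | intermediate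
10 | methyl 3-bromo-5-[(2E)-4-hydroxy-3-methylbut-2-en-1-yl]-4-methoxybenzoate | COC(=O)c1cc(Br)c(OC)c(C/C=C(\C)CO)c1 | intermediate
11 | tert-butyldimethylsilyl chloride | CC(C)(C)[Si](C)(C)Cl | starting material
12 | methyl 3-bromo-5-[(2E)-4-(tert-butyldimethylsilyloxy)-3-methylbut-2-en-1-yl]-4-methoxybenzoate | COC(=O)c1cc(Br)c(OC)c(C/C=C(\C)CO[Si](C)(C)C(C)(C)C)c1 | intermediate
13 | allyltributylstannane | C=CC[Sn](CCCC)(CCCC)CCCC | starting material
14 | methyl 3-allyl-5-[(2E)-4-(tert-butyldimethylsilyloxy)-3-methylbut-2-en-1-yl]-4-methoxybenzoate | COC(=O)c1cc(CC=C)c(OC)c(C/C=C(\C)CO[Si](C)(C)C(C)(C)C)c1 | intermediate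
15 | methyl 3-[(2E)-4-(tert-butyldimethylsilyloxy)-3-methylbut-2-en-1-yl]-4-methoxy-5-[(2E)-3-methyl-4-oxobut-2-en-1-yl]benzoate | COC(=O)c1cc(C/C=C(\C)C=O)c(OC)c(C/C=C(\C)CO[Si](C)(C)C(C)(C)C)c1 | intermediate
16 | allylmagnesium bromide | C=CC[Mg]Br | starting material
17 | (+)-B-methoxydiisopinocampheylborane (both isopinocampheyl groups from (1S,5S)-(−)-α-pinene; boron on C3, trans to the C2 methyl, on the face away from the gem-dimethyl bridge) | COB([C@H]1C[C@H]2C[C@@H]([C@@H]1C)C2(C)C)[C@H]1C[C@H]2C[C@@H]([C@@H]1C)C2(C)C | starting material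
18 | O-diisopinocampheylboryl ether (borinate) of alcohol 19, carbinol carbon R (not isolated) | COC(=O)c1cc(C/C=C(\C)[C@H](OB([C@H]2C[C@H]3C[C@@H]([C@@H]2C)C3(C)C)[C@H]2C[C@H]3C[C@@H]([C@@H]2C)C3(C)C)CC=C)c(OC)c(C/C=C(\C)CO[Si](C)(C)C(C)(C)C)c1 | intermediate
19 | methyl 3-[(2E)-4-(tert-butyldimethylsilyloxy)-3-methylbut-2-en-1-yl]-5-[(2E,4R)-4-hydroxy-3-methylhepta-2,6-dien-1-yl]-4-methoxybenzoate | COC(=O)c1cc(C/C=C(\C)[C@H](O)CC=C)c(OC)c(C/C=C(\C)CO[Si](C)(C)C(C)(C)C)c1 | intermediate
20 | 2-methyl-2-butene | CC=C(C)C | starting material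
21 | methyl 3-[(2E)-4-(tert-butyldimethylsilyloxy)-3-methylbut-2-en-1-yl]-5-[(2E,4R)-4-hydroxy-3,7-dimethylocta-2,6-dien-1-yl]-4-methoxybenzoate | COC(=O)c1cc(C/C=C(\C)[C@H](O)CC=C(C)C)c(OC)c(C/C=C(\C)CO[Si](C)(C)C(C)(C)C)c1 | intermediate
22 | methyl 3-[(2E)-4-hydroxy-3-methylbut-2-en-1-yl]-5-[(2E,4R)-4-hydroxy-3,7-dimethylocta-2,6-dien-1-yl]-4-methoxybenzoate | COC(=O)c1cc(C/C=C(\C)[C@H](O)CC=C(C)C)c(OC)c(C/C=C(\C)CO)c1 | intermediate
23 | lithium hydroxide (used as the monohydrate) | [Li+].[OH-] | starting material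
24 | lithium 3-[(2E)-4-hydroxy-3-methylbut-2-en-1-yl]-5-[(2E,4R)-4-hydroxy-3,7-dimethylocta-2,6-dien-1-yl]-4-methoxybenzoate (not isolated) | [Li+].[O-]C(=O)c1cc(C/C=C(\C)[C@H](O)CC=C(C)C)c(OC)c(C/C=C(\C)CO)c1 | intermediate
25 | 3-[(2E)-4-hydroxy-3-methylbut-2-en-1-yl]-5-[(2E,4R)-4-hydroxy-3,7-dimethylocta-2,6-dien-1-yl]-4-methoxybenzoic acid | COc1c(C/C=C(\C)CO)cc(C(=O)O)cc1C/C=C(\C)[C@H](O)CC=C(C)C | target

**Count and risk**
Total steps: 12. Longest linear sequence: 12 (fully linear from 1).

Three steps most likely to fail: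

Step 7 (Stille allylation). The bromide sits ortho to the methoxy group, and the allyl group can migrate to the conjugated propenyl isomer at 110 °C. The fallback sets out from 12 and reverses the roles of the partners. Miyaura borylation (B2pin2, PdCl2(dppf), KOAc, dioxane, 90 °C) gives the aryl pinacol boronate F1. Suzuki–Miyaura coupling of this aryl nucleophile with allyl bromide 2 as the electrophile (Pd(PPh3)4, K2CO3, THF/H2O, 60 °C) comes back to the route at 14.

Step 8 (cross-metathesis with methacrolein on the elaborated arene). Risks are isomerisation of the allylarene, oligomerisation of methacrolein and stalled conversion. The fallback sets out from 14 and reaches the enal by allylic oxidation instead. Cross-metathesis with 2-methyl-2-butene 20 (the robust partner used in step 10) gives the prenyl arene F2. SeO2 (catalytic) with t-BuOOH in CH2Cl2 at 0 °C → rt oxidises the E methyl of the electron-rich prenyl group; the alkene bearing the silyloxymethyl group is deactivated. This gives the (E)-allylic alcohol F3, together with some enal. MnO2 in CH2Cl2 takes the mixture to the enal and comes back to the route at 15.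

Step 9 (Brown allylboration). The ee falls if free Grignard reagent or magnesium salts are carried over or the temperature drifts, and the product must be separated from isopinocampheol. The fallback sets out from 15 and sets the stereocentre by reduction instead of by addition. A zinc Barbier reaction (Zn dust, allyl bromide 2, THF/saturated aqueous NH4Cl, rt) adds to the aldehyde only and gives the racemic homoallylic alcohol F4. Dess–Martin periodinane with NaHCO3 in CH2Cl2 gives the dienone F5, which is used crude because its β,γ-alkene can slip into conjugation. Corey–Bakshi–Shibata reduction with (S)-2-methyl-CBS-oxazaborolidine and catecholborane (toluene, −78 °C), with the α-methyl alkenyl group acting as the large substituent, gives the R alcohol and comes back to the route at 19.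

**Further compounds**
F1 | step 7 | methyl 3-[(2E)-4-(tert-butyldimethylsilyloxy)-3-methylbut-2-en-1-yl]-4-methoxy-5-(4,4,5,5-tetramethyl-1,3,2-dioxaborolan-2-yl)benzoate | COC(=O)c1cc(B2OC(C)(C)C(C)(C)O2)c(OC)c(C/C=C(\C)CO[Si](C)(C)C(C)(C)C)c1
F2 | step 8 | methyl 3-[(2E)-4-(tert-butyldimethylsilyloxy)-3-methylbut-2-en-1-yl]-4-methoxy-5-(3-methylbut-2-en-1-yl)benzoate | COC(=O)c1cc(CC=C(C)C)c(OC)c(C/C=C(\C)CO[Si](C)(C)C(C)(C)C)c1
F3 | step 8 | methyl 3-[(2E)-4-(tert-butyldimethylsilyloxy)-3-methylbut-2-en-1-yl]-5-[(2E)-4-hydroxy-3-methylbut-2-en-1-yl]-4-methoxybenzoate | COC(=O)c1cc(C/C=C(\C)CO)c(OC)c(C/C=C(\C)CO[Si](C)(C)C(C)(C)C)c1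
F4 | step 9 | methyl 3-[(2E)-4-(tert-butyldimethylsilyloxy)-3-methylbut-2-en-1-yl]-5-[(2E)-4-hydroxy-3-methylhepta-2,6-dien-1-yl]-4-methoxybenzoate (racemic at the carbinol carbon) | COC(=O)c1cc(C/C=C(\C)C(O)CC=C)c(OC)c(C/C=C(\C)CO[Si](C)(C)C(C)(C)C)c1
F5 | step 9 | methyl 3-[(2E)-4-(tert-butyldimethylsilyloxy)-3-methylbut-2-en-1-yl]-4-methoxy-5-[(2E)-3-methyl-4-oxohepta-2,6-dien-1-yl]benzoate | COC(=O)c1cc(C/C=C(\C)C(=O)CC=C)c(OC)c(C/C=C(\C)CO[Si](C)(C)C(C)(C)C)c1
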